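**Retrosynthetic overview**

1. Target 35 ← silyl ether 34 ← keto aldehyde 29 + vinyl iodide 32 (Nozaki–Hiyama–Kishi addition, then MnO2). 29 ← alkyne diol 20 + benzylic chloride 26 (carboalumination/cross-coupling sets the E-trisubstituted alkene).
2. 20 ← cis-fused γ-lactone 16 (ring B, a temporary ring). Its carbonyl carbon becomes the CH2 of the CH2C(=O) arm after a one-carbon Wittig homologation, and its CH2O carbon becomes the enone carbonyl.
3. 16 ← 14 by methylation of the ring-fusion enolate (second quaternary centre) ← 13 ← key [3+2] annulation of lactone aldehyde 10 with ethenyl(triphenyl)phosphonium bromide 11. A Michael addition joins the lactone α-carbon to one vinyl carbon, and an intramolecular Wittig reaction joins the other vinyl carbon to the formyl carbon.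
4. Enabling feature: in ring A (the cyclopentane) the enone carbonyl carbon and the CH2 of the CH2C(=O) arm sit cis on the two adjacent quaternary carbons, so they can be tied through oxygen as a five-membered lactone (ring B). This makes the second quaternary ring carbon a lactone α-carbon (donor) and lets the ring CH2 next to the first quaternary carbon be a formyl carbon (acceptor); the vinylphosphonium salt bridges this 1,3-donor/acceptor pair as a traceless two-carbon unit.
5. 10 ← (R)-aldehyde 7 ← epoxy silyl ether 6 (stereospecific 1,2-shift) ← epoxy alcohol 5 ← dienol 4 ← pent-1-en-4-yne 1. Ring order: ring B (steps 5–6), ring A (step 7), ring B opened again (steps 10–11).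

Key step: step 7

Remark: the tartrate enantiomer in step 2 is chosen on the assumption that the silyloxymethyl group in step 4 migrates anti to the breaking C–O bond; if the shift took the opposite course, the other tartrate would be used.

**Step 1**
Reactants: 1 pent-1-en-4-yne
Product: 4 (2E)-3-methylhexa-2,5-dien-1-ol, via alkenylalane 2 (not isolated), via lithium aluminate 3 (not isolated)
Conditions: Me3Al, Cp2ZrCl2 (20 mol%), CH2Cl2, 0 °C → rt; n-BuLi, THF, −78 → 0 °C; (CH2O)n, rt
Reagents that add atoms: trimethylaluminium (C[Al](C)C); paraformaldehyde as formaldehyde (C=O)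
Why: Negishi zirconium-catalysed carboalumination adds methyl and aluminium syn across the terminal alkyne only (methyl to the internal carbon), which fixes the E geometry, and the derived aluminate is hydroxymethylated with retention.

**Step 2**
Reactants: 4 (2E)-3-methylhexa-2,5-dien-1-ol
Product: 5 [(2R,3R)-3-methyl-3-(prop-2-en-1-yl)oxiran-2-yl]methanol
Conditions: Ti(OiPr)4 (10 mol%), D-(−)-diethyl tartrate (12 mol%), t-BuOOH, 4 Å MS, CH2Cl2, −20 °C
Reagents that add atoms: tert-butyl hydroperoxide (CC(C)(C)OO)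
Why: Sharpless asymmetric epoxidation touches only the allylic-alcohol double bond, and the D-(−)-tartrate complex should deliver oxygen to the face that gives the (2R,3R)-epoxide, the mirror image of the (2S,3S) outcome of E-3,3-disubstituted allylic alcohols with the L-(+)-tartrate.

**Step 3**
Reactants: 5 [(2R,3R)-3-methyl-3-(prop-2-en-1-yl)oxiran-2-yl]methanol
Product: 6 tert-butyl(dimethyl){[(2R,3R)-3-methyl-3-(prop-2-en-1-yl)oxiran-2-yl]methoxy}silane
Conditions: t-BuMe2SiCl, imidazole, DMF, rt
Reagents that add atoms: tert-butyl(chloro)dimethylsilane (CC(C)(C)[Si](C)(C)Cl)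
Why: Standard silylation of the primary alcohol provides the silyloxymethyl migrating group needed in step 4 and leaves the epoxide untouched.

**Step 4**
Reactants: 6 tert-butyl(dimethyl){[(2R,3R)-3-methyl-3-(prop-2-en-1-yl)oxiran-2-yl]methoxy}silane
Product: 7 (2R)-2-{[tert-butyl(dimethyl)silyl]oxymethyl}-2-methylpent-4-enal
Conditions: MeAl(OAr)2 (Ar = 4-bromo-2,6-di-tert-butylphenyl, 2 equiv), CH2Cl2, −78 °C
Reagents that add atoms: none
Why: Lewis-acid-promoted rearrangement of a 2,3-epoxy silyl ether to a β-silyloxy aldehyde (semipinacol-type 1,2-shift): the bulky aluminium phenoxide opens the epoxide at the tertiary carbon and the silyloxymethyl group migrates anti to the breaking C–O bond, so the epoxide configuration is transferred into the (R)-quaternary centre.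

**Step 5**
Reactants: 7 (2R)-2-{[tert-butyl(dimethyl)silyl]oxymethyl}-2-methylpent-4-enal
Product: 9 (3R)-5-hydroxy-3-methyloxolane-3-carbaldehyde (mixture of C-5 epimers), via dialdehyde 8 (not isolated)
Conditions: O3, CH2Cl2, −78 °C; Me2S; then 1 M HCl, THF, rt
Reagents that add atoms: ozone ([O-][O+]=O)
Why: Ozonolysis cleaves the only C=C bond to the 1,4-dialdehyde, and after acid desilylation the freed hydroxyl closes onto the CH2CHO aldehyde as a five-membered lactol, whereas the formyl group on the quaternary carbon (no α-hydrogen, so no epimerisation) cannot be reached without a four-membered ring.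

**Step 6**
Reactants: 9 (3R)-5-hydroxy-3-methyloxolane-3-carbaldehyde
Product: 10 (3R)-3-methyl-5-oxooxolane-3-carbaldehyde
Conditions: TEMPO (10 mol%), PhI(OAc)2, CH2Cl2, rt
Reagents that add atoms: none
Why: Oxoammonium-mediated oxidation converts a lactol into the lactone under anhydrous, near-neutral conditions in which a free aldehyde is not oxidised further.

**Step 7**
Reactants: 10 (3R)-3-methyl-5-oxooxolane-3-carbaldehyde; 11 ethenyl(triphenyl)phosphonium bromide
Product: 13 (1S,5R)-5-methyl-3-oxabicyclo[3.3.0]oct-6-en-2-one, via phosphonium ylide 12 (not isolated)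
Conditions: NaH (1.1 equiv), THF/DMF, 0 → 40 °C
Reagents that add atoms: none
Why: NaH deprotonates the lactone α-CH2 of 10 (the only enolisable position, because the formyl group sits on a fully substituted carbon) and the sodium enolate adds in Michael fashion to the cationic vinylphosphonium salt 11, which forms the first ring bond and leaves the non-stabilised ylide 12; the ylide carbon then attacks the neighbouring formyl carbon and the oxaphosphetane collapses to the ring cis-alkene, which forms the second ring bond and expels Ph3P=O, so that the two vinyl carbons arrive as a traceless two-carbon unit. The closest known reaction type is the Schweizer cyclopentene annulation, conjugate addition of a carbanion to vinyltriphenylphosphonium bromide followed by intramolecular Wittig olefination of a γ-carbonyl group. Ring A closes by this intramolecular carbonyl olefination, formally a 5-exo-trig attack of the ylide carbon on C=O, onto the preformed lactone ring B. The one new stereocentre, the ring-fusion CH α to the lactone carbonyl, is controlled by the existing quaternary centre through the ring: a bicyclo[3.3.0]octene can only close cis, and a Michael adduct with its side chain trans to the formyl group can epimerise through the lactone enolate before it closes. The quaternary centre of 10 has no α-hydrogen and keeps its configuration. The step needs C-alkylation of the enolate by 11 to outrun aldol addition to the aldehyde of a second molecule, which the high electrophilicity of the unhindered cationic acceptor, the neopentyl-type hindrance of the non-enolisable aldehyde, the reversibility of any aldolate and the irreversible Wittig closure are expected to secure.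

**Step 8**
Reactants: 13 (1S,5R)-5-methyl-3-oxabicyclo[3.3.0]oct-6-en-2-one
Product: 14 (1S,5R)-5-methyl-3-oxabicyclo[3.3.0]octan-2-one
Conditions: H2 (1 atm), Pd/C (palladium on carbon), EtOAc, rt
Reagents that add atoms: none
Why: Heterogeneous hydrogenation saturates the unhindered cis-disubstituted ring alkene before any other alkene is present; no stereocentre is formed and the lactone is inert.

**Step 9**
Reactants: 14 (1S,5R)-5-methyl-3-oxabicyclo[3.3.0]octan-2-one
Product: 16 (1S,5R)-1,5-dimethyl-3-oxabicyclo[3.3.0]octan-2-one, via lithium enolate 15 (not isolated)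
Conditions: LiN(iPr)2, THF, −78 °C; MeI, DMPU, −78 → 0 °C
Reagents that add atoms: iodomethane (CI)
Why: Enolate alkylation at the single α-carbon of the lactone, the ring-fusion CH; iodomethane can only be accepted on the face that keeps the bicyclo[3.3.0]octane cis-fused, which sets the second quaternary centre with the two methyl groups cis.

**Step 10**
Reactants: 16 (1S,5R)-1,5-dimethyl-3-oxabicyclo[3.3.0]octan-2-one
Product: 17 (1S,5R)-1,5-dimethyl-3-oxabicyclo[3.3.0]octan-2-ol (mixture of C-2 epimers)
Conditions: i-Bu2AlH, CH2Cl2, −78 °C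
Reagents that add atoms: none
Why: Partial hydride reduction of a lactone stops at the lactol because the tetrahedral aluminium hemiacetal is stable at −78 °C; both stereocentres are quaternary and cannot epimerise.

**Step 11**
Reactants: 17 (1S,5R)-1,5-dimethyl-3-oxabicyclo[3.3.0]octan-2-ol
Product: 19 (1R,6R)-1,6-dimethyl-3-oxabicyclo[4.3.0]nonan-4-ol (mixture of C-4 epimers), via enol ether 18 (not isolated)
Conditions: [Ph3PCH2OMe]Cl, KOt-Bu, THF, 0 °C → reflux; then 2 M HCl, THF, rt
Reagents that add atoms: (methoxymethyl)triphenylphosphonium chloride (COC[P+](c1ccccc1)(c1ccccc1)c1ccccc1.[Cl-]); water (O)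
Why: Wittig methoxymethylenation of the open hydroxy-aldehyde form of the lactol and hydrolysis of the enol ether give a one-carbon homologation, which turns the former lactone carbon into the CH2 of the side arm; the new aldehyde is trapped by the neighbouring CH2OH as a six-membered lactol.

**Step 12**
Reactants: 19 (1R,6R)-1,6-dimethyl-3-oxabicyclo[4.3.0]nonan-4-ol
Product: 20 1-[(1R,2R)-2-(hydroxymethyl)-1,2-dimethylcyclopentyl]pent-4-yn-2-ol (mixture of C-2 epimers)
Conditions: HC≡CCH2Br, Zn dust, THF/sat. aq NH4Cl, 0 °C → rt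
Reagents that add atoms: 3-bromoprop-1-yne (C#CCBr)
Why: Barbier-type zinc propargylation of the aldehyde in equilibrium with lactol 19 gives the homopropargylic alcohol and tolerates the free hydroxyl; the new carbinol carbon is oxidised later, so its configuration is immaterial.

**Step 13**
Reactants: 21 4-methoxy-3-methylphenol
Product: 22 (4-methoxy-3-methylphenoxy)tri(propan-2-yl)silane
Conditions: i-Pr3SiCl, imidazole, DMF, rt
Reagents that add atoms: chlorotri(propan-2-yl)silane (CC(C)[Si](Cl)(C(C)C)C(C)C)
Why: Silylation of the phenol with a bulky group that withstands organolithium and organoaluminium reagents and shields its own ortho positions from metalation.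

**Step 14**
Reactants: 22 (4-methoxy-3-methylphenoxy)tri(propan-2-yl)silane
Product: 25 (2-methoxy-3-methyl-5-{[tri(propan-2-yl)silyl]oxy}phenyl)methanol, via aryllithium 23 (not isolated), via benzaldehyde 24 (not isolated)
Conditions: n-BuLi, TMEDA, Et2O, 0 °C → rt; DMF, −78 → 0 °C; then NaBH4, MeOH, 0 °C
Reagents that add atoms: N,N-dimethylformamide (CN(C)C=O)
Why: Directed ortho-metalation: the methoxy group directs lithiation to its only free ortho position, DMF formylates the aryllithium and borohydride reduces the aldehyde in the same flask.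

**Step 15**
Reactants: 25 (2-methoxy-3-methyl-5-{[tri(propan-2-yl)silyl]oxy}phenyl)methanol
Product: 26 [3-(chloromethyl)-4-methoxy-5-methylphenoxy]tri(propan-2-yl)silane
Conditions: SOCl2, pyridine, CH2Cl2, 0 °C
Reagents that add atoms: thionyl chloride (ClS(Cl)=O)
Why: Chlorination of an electron-rich benzylic alcohol through its chlorosulfite, with pyridine buffering the HCl so that the aryl silyl ether survives.

**Step 16**
Reactants: 20 1-[(1R,2R)-2-(hydroxymethyl)-1,2-dimethylcyclopentyl]pent-4-yn-2-ol; 26 [3-(chloromethyl)-4-methoxy-5-methylphenoxy]tri(propan-2-yl)silane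
Product: 28 (4E)-1-[(1R,2R)-2-(hydroxymethyl)-1,2-dimethylcyclopentyl]-6-(2-methoxy-3-methyl-5-{[tri(propan-2-yl)silyl]oxy}phenyl)-4-methylhex-4-en-2-ol (mixture of C-2 epimers), via alkenylalane 27 (not isolated)
Conditions: Me3Al (5 equiv), Cp2ZrCl2 (0.5 equiv), CH2Cl2, 0 °C → rt; then 26, Pd(PPh3)4 (5 mol%), THF, rt
Reagents that add atoms: trimethylaluminium (C[Al](C)C)
Why: Negishi carboalumination (hydroxyls carried as aluminium alkoxides, methyl to the internal alkyne carbon, syn addition) followed by palladium-catalysed Negishi coupling of the alkenylalane with the benzylic chloride with retention, which builds the E-trisubstituted alkene with the arylmethyl group cis to the methyl group.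

**Step 17**
Reactants: 28 (4E)-1-[(1R,2R)-2-(hydroxymethyl)-1,2-dimethylcyclopentyl]-6-(2-methoxy-3-methyl-5-{[tri(propan-2-yl)silyl]oxy}phenyl)-4-methylhex-4-en-2-ol
Product: 29 (1R,2R)-2-[(4E)-6-(2-methoxy-3-methyl-5-{[tri(propan-2-yl)silyl]oxy}phenyl)-4-methyl-2-oxohex-4-en-1-yl]-1,2-dimethylcyclopentane-1-carbaldehyde
Conditions: (COCl)2, DMSO, CH2Cl2, −78 °C; i-Pr2NEt, −78 → −30 °C
Reagents that add atoms: none
Why: Swern oxidation converts both hydroxyls into alkoxysulfonium ions before the base is added, so the primary and the secondary alcohol are oxidised together and no lactol (hence no lactone) can form, while the hindered amine at low temperature should leave the β,γ-unsaturated ketone unconjugated.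

**Step 18**
Reactants: 30 2-methylbut-3-yn-2-ol
Product: 31 (3E)-2-methyl-4-(tributylstannyl)but-3-en-2-ol
Conditions: Bu3SnH, AIBN (cat.), 80 °C
Reagents that add atoms: tributylstannane (CCCC[SnH](CCCC)CCCC)
Why: Radical hydrostannation of a terminal propargylic alcohol places tin on the terminal carbon and equilibrates to the E-alkenylstannane.

**Step 19**
Reactants: 31 (3E)-2-methyl-4-(tributylstannyl)but-3-en-2-ol
Product: 32 (3E)-4-iodo-2-methylbut-3-en-2-ol
Conditions: I2, CH2Cl2, 0 °C
Reagents that add atoms: iodine (II)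
Why: Iododestannylation replaces tin by iodine with retention of the E geometry.

**Step 20**
Reactants: 29 (1R,2R)-2-[(4E)-6-(2-methoxy-3-methyl-5-{[tri(propan-2-yl)silyl]oxy}phenyl)-4-methyl-2-oxohex-4-en-1-yl]-1,2-dimethylcyclopentane-1-carbaldehyde; 32 (3E)-4-iodo-2-methylbut-3-en-2-ol
Product: 33 (4E)-1-[(1R,2R)-2-[(2E)-1,4-dihydroxy-4-methylpent-2-en-1-yl]-1,2-dimethylcyclopentyl]-6-(2-methoxy-3-methyl-5-{[tri(propan-2-yl)silyl]oxy}phenyl)-4-methylhex-4-en-2-one (mixture of carbinol epimers)
Conditions: CrCl2 (excess), NiCl2 (cat.), DMF, rt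
Reagents that add atoms: none
Why: Nozaki–Hiyama–Kishi reaction: the alkenylchromium reagent adds to aldehydes but not to ketones, is non-basic (the acidic CH2 of the β,γ-unsaturated ketone is left alone), tolerates the free tertiary alcohol and retains the E geometry; the new carbinol centre is oxidised in the next step.

**Step 21**
Reactants: 33 (4E)-1-[(1R,2R)-2-[(2E)-1,4-dihydroxy-4-methylpent-2-en-1-yl]-1,2-dimethylcyclopentyl]-6-(2-methoxy-3-methyl-5-{[tri(propan-2-yl)silyl]oxy}phenyl)-4-methylhex-4-en-2-one
Product: 34 (4E)-1-[(1R,2R)-2-[(2E)-4-hydroxy-4-methylpent-2-enoyl]-1,2-dimethylcyclopentyl]-6-(2-methoxy-3-methyl-5-{[tri(propan-2-yl)silyl]oxy}phenyl)-4-methylhex-4-en-2-one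
Conditions: MnO2 (activated, excess), CH2Cl2, rt
Reagents that add atoms: none
Why: MnO2 oxidises the secondary allylic alcohol selectively to the E-enone under neutral conditions; the tertiary allylic alcohol, the silyl ether and the β,γ-unsaturated ketone are not affected.

**Step 22**
Reactants: 34 (4E)-1-[(1R,2R)-2-[(2E)-4-hydroxy-4-methylpent-2-enoyl]-1,2-dimethylcyclopentyl]-6-(2-methoxy-3-methyl-5-{[tri(propan-2-yl)silyl]oxy}phenyl)-4-methylhex-4-en-2-one
Product: 35 (4E)-1-[(1R,2R)-2-[(2E)-4-hydroxy-4-methylpent-2-enoyl]-1,2-dimethylcyclopentyl]-6-(5-hydroxy-2-methoxy-3-methylphenyl)-4-methylhex-4-en-2-one (CNP0305066.1)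
Conditions: Bu4NF, AcOH, THF, 0 °C
Reagents that add atoms: none
Why: Fluoride cleaves the aryl silyl ether, and the acetic acid buffer keeps the medium non-basic so that the β,γ-double bond should not move into conjugation and the γ-hydroxy enone is left intact.

**Compound list**

1 | pent-1-en-4-yne | C#CCC=C | starting material
2 | dimethyl[(1E)-2-methylpenta-1,4-dien-1-yl]alumane | C[Al](C)/C=C(\C)CC=C | intermediate
3 | lithium butyl(dimethyl)[(1E)-2-methylpenta-1,4-dien-1-yl]aluminate | [Li+].CCCC[Al-](C)(C)/C=C(\C)CC=C | intermediate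
4 | (2E)-3-methylhexa-2,5-dien-1-ol | OC/C=C(\C)CC=C | intermediate
5 | [(2R,3R)-3-methyl-3-(prop-2-en-1-yl)oxiran-2-yl]methanol | OC[C@H]1O[C@]1(C)CC=C | intermediate
6 | tert-butyl(dimethyl){[(2R,3R)-3-methyl-3-(prop-2-en-1-yl)oxiran-2-yl]methoxy}silane | CC(C)(C)[Si](C)(C)OC[C@H]1O[C@]1(C)CC=C | intermediate
7 | (2R)-2-{[tert-butyl(dimethyl)silyl]oxymethyl}-2-methylpent-4-enal | C=CC[C@@](C)(C=O)CO[Si](C)(C)C(C)(C)C | intermediate
8 | (2R)-2-{[tert-butyl(dimethyl)silyl]oxymethyl}-2-methylbutanedial | O=CC[C@@](C)(C=O)CO[Si](C)(C)C(C)(C)C | intermediate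
9 | (3R)-5-hydroxy-3-methyloxolane-3-carbaldehyde (mixture of C-5 epimers) | O=C[C@]1(C)CC(O)OC1 | intermediate
10 | (3R)-3-methyl-5-oxooxolane-3-carbaldehyde | O=C[C@]1(C)CC(=O)OC1 | intermediate
11 | ethenyl(triphenyl)phosphonium bromide | C=C[P+](c1ccccc1)(c1ccccc1)c1ccccc1.[Br-] | starting material
12 | (3R)-3-methyl-5-oxo-4-[2-(triphenyl-λ5-phosphanylidene)ethyl]oxolane-3-carbaldehyde (both C-4 epimers) | O=C[C@]1(C)C(CC=P(c2ccccc2)(c2ccccc2)c2ccccc2)C(=O)OC1 | intermediate
13 | (1S,5R)-5-methyl-3-oxabicyclo[3.3.0]oct-6-en-2-one | O=C2[C@H]1CC=C[C@@]1(C)CO2 | intermediate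
14 | (1S,5R)-5-methyl-3-oxabicyclo[3.3.0]octan-2-one | O=C2[C@H]1CCC[C@@]1(C)CO2 | intermediate
15 | lithium enolate of 14 | [Li]OC1=C2CCC[C@@]2(C)CO1 | intermediate
16 | (1S,5R)-1,5-dimethyl-3-oxabicyclo[3.3.0]octan-2-one | O=C2[C@@]1(C)CCC[C@@]1(C)CO2 | intermediate
17 | (1S,5R)-1,5-dimethyl-3-oxabicyclo[3.3.0]octan-2-ol (mixture of C-2 epimers) | OC2[C@@]1(C)CCC[C@@]1(C)CO2 | intermediate
18 | [(1R,2R)-2-(2-methoxyethenyl)-1,2-dimethylcyclopentyl]methanol (E/Z mixture) | COC=C[C@@]1(C)CCC[C@@]1(C)CO | intermediate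
19 | (1R,6R)-1,6-dimethyl-3-oxabicyclo[4.3.0]nonan-4-ol (mixture of C-4 epimers) | OC3C[C@@]1(C)CCC[C@@]1(C)CO3 | intermediate
20 | 1-[(1R,2R)-2-(hydroxymethyl)-1,2-dimethylcyclopentyl]pent-4-yn-2-ol (mixture of C-2 epimers) | C#CCC(O)C[C@@]1(C)CCC[C@@]1(C)CO | intermediate
21 | 4-methoxy-3-methylphenol | COc1ccc(O)cc1C | starting material
22 | (4-methoxy-3-methylphenoxy)tri(propan-2-yl)silane | COc1ccc(O[Si](C(C)C)(C(C)C)C(C)C)cc1C | intermediate
23 | (2-methoxy-3-methyl-5-{[tri(propan-2-yl)silyl]oxy}phenyl)lithium | COc1c(C)cc(O[Si](C(C)C)(C(C)C)C(C)C)cc1[Li] | intermediate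
24 | 2-methoxy-3-methyl-5-{[tri(propan-2-yl)silyl]oxy}benzaldehyde | COc1c(C)cc(O[Si](C(C)C)(C(C)C)C(C)C)cc1C=O | intermediate
25 | (2-methoxy-3-methyl-5-{[tri(propan-2-yl)silyl]oxy}phenyl)methanol | COc1c(C)cc(O[Si](C(C)C)(C(C)C)C(C)C)cc1CO | intermediate
26 | [3-(chloromethyl)-4-methoxy-5-methylphenoxy]tri(propan-2-yl)silane | COc1c(C)cc(O[Si](C(C)C)(C(C)C)C(C)C)cc1CCl | intermediate
27 | alkenylalane of 20 with both hydroxyls as dimethylaluminium alkoxides | C[Al](C)/C=C(\C)CC(O[Al](C)C)C[C@@]1(C)CCC[C@@]1(C)CO[Al](C)C | intermediate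
28 | (4E)-1-[(1R,2R)-2-(hydroxymethyl)-1,2-dimethylcyclopentyl]-6-(2-methoxy-3-methyl-5-{[tri(propan-2-yl)silyl]oxy}phenyl)-4-methylhex-4-en-2-ol (mixture of C-2 epimers) | COc1c(C)cc(O[Si](C(C)C)(C(C)C)C(C)C)cc1C/C=C(\C)CC(O)C[C@@]1(C)CCC[C@@]1(C)CO | intermediate
29 | (1R,2R)-2-[(4E)-6-(2-methoxy-3-methyl-5-{[tri(propan-2-yl)silyl]oxy}phenyl)-4-methyl-2-oxohex-4-en-1-yl]-1,2-dimethylcyclopentane-1-carbaldehyde | COc1c(C)cc(O[Si](C(C)C)(C(C)C)C(C)C)cc1C/C=C(\C)CC(=O)C[C@@]1(C)CCC[C@@]1(C)C=O | intermediate
30 | 2-methylbut-3-yn-2-ol | CC(C)(O)C#C | starting material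
31 | (3E)-2-methyl-4-(tributylstannyl)but-3-en-2-ol | CCCC[Sn](CCCC)(CCCC)/C=C/C(C)(C)O | intermediate
32 | (3E)-4-iodo-2-methylbut-3-en-2-ol | CC(C)(O)/C=C/I | intermediate
33 | (4E)-1-[(1R,2R)-2-[(2E)-1,4-dihydroxy-4-methylpent-2-en-1-yl]-1,2-dimethylcyclopentyl]-6-(2-methoxy-3-methyl-5-{[tri(propan-2-yl)silyl]oxy}phenyl)-4-methylhex-4-en-2-one (mixture of carbinol epimers) | COc1c(C)cc(O[Si](C(C)C)(C(C)C)C(C)C)cc1C/C=C(\C)CC(=O)C[C@@]1(C)CCC[C@@]1(C)C(O)/C=C/C(C)(C)O | intermediate
34 | (4E)-1-[(1R,2R)-2-[(2E)-4-hydroxy-4-methylpent-2-enoyl]-1,2-dimethylcyclopentyl]-6-(2-methoxy-3-methyl-5-{[tri(propan-2-yl)silyl]oxy}phenyl)-4-methylhex-4-en-2-one | COc1c(C)cc(O[Si](C(C)C)(C(C)C)C(C)C)cc1C/C=C(\C)CC(=O)C[C@@]1(C)CCC[C@@]1(C)C(=O)/C=C/C(C)(C)O | intermediate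
35 | (4E)-1-[(1R,2R)-2-[(2E)-4-hydroxy-4-methylpent-2-enoyl]-1,2-dimethylcyclopentyl]-6-(5-hydroxy-2-methoxy-3-methylphenyl)-4-methylhex-4-en-2-one (CNP0305066.1) | COc1c(C)cc(O)cc1C/C=C(\C)CC(=O)C[C@@]1(C)CCC[C@@]1(C)C(=O)/C=C/C(C)(C)O | target

**Step count and risks**

Total steps: 22. Longest linear sequence: 17 (steps 1–12, 16, 17, 20, 21, 22).

Steps most likely to fail:

1. Step 7. The lactone enolate may add to the formyl group of a second molecule, or the vinylphosphonium salt may be consumed by oligomerisation, before the Michael/Wittig sequence closes the ring; a Michael adduct may also be protonated and fail to form the ylide again. The fallback sets out from 10. Wittig methylenation (Ph3P=CH2, THF) should give (4S)-4-ethenyl-4-methyloxolan-2-one F1. Enolate allylation (LiN(iPr)2, allyl bromide) should give (4R)-4-ethenyl-4-methyl-3-(prop-2-en-1-yl)oxolan-2-one F2 as both C-3 epimers, which interconvert through the enolate. Ring-closing metathesis with second-generation Grubbs catalyst, RuCl2(=CHPh)(H2IMes)(PCy3), should close only the epimer with allyl and vinyl cis. The fallback comes back to the route at 13.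

2. Step 16. The alkenylalane carries two aluminium alkoxides and may transmetallate to palladium too slowly, so that protodealumination or reductive dimerisation of the benzylic chloride takes over. The fallback sets out from 20. The same carboalumination is quenched with I2 to give the isolable (4E)-1-[(1R,2R)-2-(hydroxymethyl)-1,2-dimethylcyclopentyl]-5-iodo-4-methylpent-4-en-2-ol F3. Chloride 26 is converted with zinc dust and LiCl into chloro[(2-methoxy-3-methyl-5-{[tri(propan-2-yl)silyl]oxy}phenyl)methyl]zinc F4. The two are joined in a Negishi coupling with reversed polarity (Pd(PPh3)4, THF). The fallback comes back at 28.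

3. Step 20. Addition of the alkenylchromium reagent to an aldehyde flanked by two quaternary carbons may be slow, which leaves time for Lewis-acid-induced migration of the β,γ-double bond or for reduction of the aldehyde. The fallback sets out from 28 and replaces steps 17, 20 and 21. Oxidative lactonisation (TEMPO, PhI(OAc)2) should give (1R,6R)-4-[(2E)-4-(2-methoxy-3-methyl-5-{[tri(propan-2-yl)silyl]oxy}phenyl)-2-methylbut-2-en-1-yl]-1,6-dimethyl-3-oxabicyclo[4.3.0]nonan-2-one F5. Iodide 32 with t-BuLi (3 equiv, −78 °C) gives the dilithium reagent lithium (3E)-4-lithio-2-methylbut-3-en-2-olate F6, whose single addition to F5 should stop at the hemiketal stage and give, after work-up, the hydroxy enone (4E)-1-[(1R,2R)-2-[(2E)-4-hydroxy-4-methylpent-2-enoyl]-1,2-dimethylcyclopentyl]-6-(2-methoxy-3-methyl-5-{[tri(propan-2-yl)silyl]oxy}phenyl)-4-methylhex-4-en-2-ol F7. Dess–Martin periodinane (NaHCO3, CH2Cl2) then oxidises the remaining secondary alcohol. The fallback comes back at 34.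

**Further compounds**

F1 | step 7 | (4S)-4-ethenyl-4-methyloxolan-2-one | C=C[C@]1(C)CC(=O)OC1
F2 | step 7 | (4R)-4-ethenyl-4-methyl-3-(prop-2-en-1-yl)oxolan-2-one (both C-3 epimers) | C=CCC1C(=O)OC[C@]1(C)C=C
F3 | step 16 | (4E)-1-[(1R,2R)-2-(hydroxymethyl)-1,2-dimethylcyclopentyl]-5-iodo-4-methylpent-4-en-2-ol | I/C=C(\C)CC(O)C[C@@]1(C)CCC[C@@]1(C)CO
F4 | step 16 | chloro[(2-methoxy-3-methyl-5-{[tri(propan-2-yl)silyl]oxy}phenyl)methyl]zinc | COc1c(C)cc(O[Si](C(C)C)(C(C)C)C(C)C)cc1C[Zn]Cl
F5 | step 20 | (1R,6R)-4-[(2E)-4-(2-methoxy-3-methyl-5-{[tri(propan-2-yl)silyl]oxy}phenyl)-2-methylbut-2-en-1-yl]-1,6-dimethyl-3-oxabicyclo[4.3.0]nonan-2-one | COc1c(C)cc(O[Si](C(C)C)(C(C)C)C(C)C)cc1C/C=C(\C)CC3C[C@@]1(C)CCC[C@@]1(C)C(=O)O3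
F6 | step 20 | lithium (3E)-4-lithio-2-methylbut-3-en-2-olate | [Li]/C=C/C(C)(C)O[Li]
F7 | step 20 | (4E)-1-[(1R,2R)-2-[(2E)-4-hydroxy-4-methylpent-2-enoyl]-1,2-dimethylcyclopentyl]-6-(2-methoxy-3-methyl-5-{[tri(propan-2-yl)silyl]oxy}phenyl)-4-methylhex-4-en-2-ol | COc1c(C)cc(O[Si](C(C)C)(C(C)C)C(C)C)cc1C/C=C(\C)CC(O)C[C@@]1(C)CCC[C@@]1(C)C(=O)/C=C/C(C)(C)O
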